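**Retrosynthetic overview**
- Ferutinin ⇒ jaeschkeanadiol + 4-acetoxybenzoic acid (acyl C–O bond last); the tertiary carbinol ⇒ isopropyl addition to a C4 ketone.
- The C6–O bond ⇒ conjugate borylation/oxidation of a bicyclic α-alkylidene cyclopentanone, which also sets the trans ring fusion at C5.
- That enone ⇒ ring-closing metathesis of a cyclopentanone α-ketol, then dehydration; the α-ketol ⇒ 2-methoxy enone + 3-methylbut-3-enyl Grignard reagent.
- The quaternary carbon ⇒ Claisen relay of a stereocentre created in an enantioselective C–O allylation of cyclotene (the key C–O bond).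
- Ring order: the cyclopentane is bought (cyclotene); the cycloheptene is closed second, by metathesis.

Assumption: compound 2 is bought (otherwise one step from crotyl alcohol and methyl chloroformate); positions C1–C10 follow daucane numbering (C1 quaternary ring-fusion carbon, C4 isopropyl carbinol, C5 ring-fusion CH, C6 ester carbon, C8=C9 ring alkene).

Step 1
Reactants: 1 2-hydroxy-3-methylcyclopent-2-en-1-one (cyclotene); 2 (E)-but-2-en-1-yl methyl carbonate
Product: 4 (5S)-5-[(2E)-but-2-en-1-yl]-2-hydroxy-5-methylcyclopent-2-en-1-one, via allyl enol ether 3 (not isolated)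
Conditions: [Ir(cod)Cl]2 (2 mol%), Feringa-type phosphoramidite (Sa,S,S)-L (4 mol%), TBD (8 mol%), THF, 35 °C; SiO2 plug; then PhMe, 130 °C
Reagents that add atoms: none
Why: Proposed new method: the allyl–iridium complex formed from 2 is attacked at its substituted terminus by the phenol-like enol oxygen of 1 (its carbon terminus is too hindered to compete), which makes the C–O bond and the R carbinol centre of 3 (the ligand antipode is chosen for R), and the Claisen rearrangement of this diosphenol ether then carries that centre through a chair transition state (methyl equatorial) onto the methyl-bearing ring carbon to give the S quaternary centre of 4; the closest known reaction type is iridium-catalysed enantioselective allylic etherification of phenoxides followed by Claisen rearrangement of diosphenol allyl ethers.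

Step 2
Reactants: 4 (5S)-5-[(2E)-but-2-en-1-yl]-2-hydroxy-5-methylcyclopent-2-en-1-one
Product: 5 (5S)-5-[(2E)-but-2-en-1-yl]-2-methoxy-5-methylcyclopent-2-en-1-one
Conditions: Me2SO4, K2CO3, acetone, 56 °C
Reagents that add atoms: dimethyl sulfate COS(=O)(=O)OC
Why: Williamson-type O-alkylation of the acidic enol by a hard electrophile masks it as an enol ether that survives the next organometallic addition, and no stereocentre is touched.

Step 3
Reactants: 5 (5S)-5-[(2E)-but-2-en-1-yl]-2-methoxy-5-methylcyclopent-2-en-1-one; 6 4-bromo-2-methylbut-1-ene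
Product: 9 (3R)-3-[(2E)-but-2-en-1-yl]-2-hydroxy-3-methyl-2-(3-methylbut-3-en-1-yl)cyclopentan-1-one (C2 epimers), via Grignard reagent 7 (not isolated), via tertiary carbinol 8 (not isolated)
Conditions: 6, Mg, THF, 40 °C; CeCl3, −78 °C; then 5, −78 → 0 °C; then 1 M HCl, THF, 0 °C
Reagents that add atoms: water O
Why: Organocerium (Imamoto) 1,2-addition to the hindered enone carbonyl avoids enolisation and 1,4-addition, and mild acid hydrolysis of the enol ether (the classical 2-alkoxyenone route to α-ketols) frees the C4 ketone, the new carbinol centre forming as a mixture that is erased in step 5.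

Step 4
Reactants: 9 (3R)-3-[(2E)-but-2-en-1-yl]-2-hydroxy-3-methyl-2-(3-methylbut-3-en-1-yl)cyclopentan-1-one (C2 epimers)
Product: 10 (3aR)-8a-hydroxy-3a,6-dimethyl-3,3a,4,7,8,8a-hexahydroazulen-1(2H)-one (C8a epimers)
Conditions: second-generation Grubbs catalyst RuCl2(=CHPh)(SIMes)(PCy3) (5 mol%), CH2Cl2 (5 mM), 40 °C
Reagents that add atoms: none
Why: Ring-closing metathesis between the butenyl arm on the quaternary carbon and the 1,1-disubstituted alkene closes the seven-membered ring as its trisubstituted C8=C9 alkene with loss of propene, and both carbinol epimers cyclise and converge in step 5.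

Step 5
Reactants: 10 (3aR)-8a-hydroxy-3a,6-dimethyl-3,3a,4,7,8,8a-hexahydroazulen-1(2H)-one (C8a epimers)
Product: 11 (3aR)-3a,6-dimethyl-3,3a,4,7-tetrahydroazulen-1(2H)-one
Conditions: SOCl2, pyridine, CH2Cl2, −20 → 0 °C
Reagents that add atoms: none
Why: Pyridine-mediated E2 elimination of the chlorosulfite of the tertiary α-ketol (as in the dehydration of 17-hydroxy-20-keto steroids) can only run toward C6 because C1 is quaternary, so both epimers give the same α-alkylidene ketone.

Step 6
Reactants: 11 (3aR)-3a,6-dimethyl-3,3a,4,7-tetrahydroazulen-1(2H)-one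
Product: 13 (3aR,8S,8aS)-8-hydroxy-3a,6-dimethyl-3,3a,4,7,8,8a-hexahydroazulen-1(2H)-one, via boronate 12 (not isolated)
Conditions: CuCl (5 mol%), (R,R)-QuinoxP* (6 mol%), NaOtBu (4 mol%), B2pin2, MeOH, THF, 0 °C; then NaBO3·4H2O, THF–H2O, 23 °C
Reagents that add atoms: bis(pinacolato)diboron CC1(C)OB(OC1(C)C)B1OC(C)(C)C(C)(C)O1; sodium perborate [Na+].[O-]OB=O
Why: Copper-catalysed conjugate borylation puts boron on the β-carbon C6 under ligand control (the antipode is chosen that adds on the face anti to the angular methyl, catalyst control outweighing the small substrate bias), methanol protonates the enolate at C5 axially on that same face to give the trans ring fusion, and perborate turns the C–B bond into the C6–O bond with retention.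

Step 7
Reactants: 13 (3aR,8S,8aS)-8-hydroxy-3a,6-dimethyl-3,3a,4,7,8,8a-hexahydroazulen-1(2H)-one; 14 isopropylmagnesium chloride
Product: 15 (3R,3aS,4S,8aR)-6,8a-dimethyl-3-(propan-2-yl)-1,2,3,3a,4,5,8,8a-octahydroazulene-3,4-diol (jaeschkeanadiol)
Conditions: 14 (3 equiv), CeCl3 (3 equiv), THF, −78 → −20 °C; aq. NH4Cl
Reagents that add atoms: none
Why: Organocerium 1,2-addition (Imamoto conditions suppress enolisation, reduction and retro-aldol cleavage) to the cyclopentanone, whose β face is blocked by the angular methyl and the C5–C6 bond, brings isopropyl in from the α face so that the tertiary hydroxyl ends β (4R).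

Step 8
Reactants: 15 (3R,3aS,4S,8aR)-6,8a-dimethyl-3-(propan-2-yl)-1,2,3,3a,4,5,8,8a-octahydroazulene-3,4-diol; 16 4-(acetyloxy)benzoic acid
Product: 18 (3R,3aS,4S,8aR)-3-hydroxy-6,8a-dimethyl-3-(propan-2-yl)-1,2,3,3a,4,5,8,8a-octahydroazulen-4-yl 4-hydroxybenzoate (ferutinine), via aryl acetate 17 (not isolated)
Conditions: 16, DCC, DMAP, CH2Cl2, 23 °C; then pyrrolidine, 23 °C
Reagents that add atoms: none
Why: Steglich esterification acylates only the secondary C6 hydroxyl (the tertiary one is inert) without touching any stereocentre, and pyrrolidine aminolysis then removes the more electrophilic phenolic acetate selectively.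

**Compound list**
1 | 2-hydroxy-3-methylcyclopent-2-en-1-one (cyclotene) | CC1=C(O)C(=O)CC1 | starting material
2 | (E)-but-2-en-1-yl methyl carbonate | C/C=C/COC(=O)OC | starting material
3 | 2-{[(2R)-but-3-en-2-yl]oxy}-3-methylcyclopent-2-en-1-one | CC1=C(O[C@H](C)C=C)C(=O)CC1 | intermediate
4 | (5S)-5-[(2E)-but-2-en-1-yl]-2-hydroxy-5-methylcyclopent-2-en-1-one | C/C=C/C[C@@]1(C)CC=C(O)C1=O | intermediate
5 | (5S)-5-[(2E)-but-2-en-1-yl]-2-methoxy-5-methylcyclopent-2-en-1-one | C/C=C/C[C@@]1(C)CC=C(OC)C1=O | intermediate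
6 | 4-bromo-2-methylbut-1-ene | CC(=C)CCBr | starting material
7 | (3-methylbut-3-en-1-yl)magnesium bromide | CC(=C)CC[Mg]Br | intermediate
8 | (5S)-5-[(2E)-but-2-en-1-yl]-2-methoxy-5-methyl-1-(3-methylbut-3-en-1-yl)cyclopent-2-en-1-ol (C1 epimers) | C/C=C/C[C@@]1(C)CC=C(OC)C1(O)CCC(C)=C | intermediate
9 | (3R)-3-[(2E)-but-2-en-1-yl]-2-hydroxy-3-methyl-2-(3-methylbut-3-en-1-yl)cyclopentan-1-one (C2 epimers) | C/C=C/C[C@@]1(C)CCC(=O)C1(O)CCC(C)=C | intermediate
10 | (3aR)-8a-hydroxy-3a,6-dimethyl-3,3a,4,7,8,8a-hexahydroazulen-1(2H)-one (C8a epimers) | CC1=CC[C@@]2(C)CCC(=O)C2(O)CC1 | intermediate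
11 | (3aR)-3a,6-dimethyl-3,3a,4,7-tetrahydroazulen-1(2H)-one | CC1=CC[C@@]2(C)CCC(=O)C2=CC1 | intermediate
12 | (3aR,8S,8aR)-3a,6-dimethyl-8-(4,4,5,5-tetramethyl-1,3,2-dioxaborolan-2-yl)-3,3a,4,7,8,8a-hexahydroazulen-1(2H)-one | CC1=CC[C@@]2(C)CCC(=O)[C@@H]2[C@@H](B3OC(C)(C)C(C)(C)O3)C1 | intermediate
13 | (3aR,8S,8aS)-8-hydroxy-3a,6-dimethyl-3,3a,4,7,8,8a-hexahydroazulen-1(2H)-one | CC1=CC[C@@]2(C)CCC(=O)[C@@H]2[C@@H](O)C1 | intermediate
14 | isopropylmagnesium chloride | CC(C)[Mg]Cl | starting material
15 | (3R,3aS,4S,8aR)-6,8a-dimethyl-3-(propan-2-yl)-1,2,3,3a,4,5,8,8a-octahydroazulene-3,4-diol (jaeschkeanadiol) | CC1=CC[C@@]2(C)CC[C@@](O)(C(C)C)[C@@H]2[C@@H](O)C1 | intermediate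
16 | 4-(acetyloxy)benzoic acid | CC(=O)Oc1ccc(cc1)C(O)=O | starting material
17 | (3R,3aS,4S,8aR)-3-hydroxy-6,8a-dimethyl-3-(propan-2-yl)-1,2,3,3a,4,5,8,8a-octahydroazulen-4-yl 4-(acetyloxy)benzoate | CC1=CC[C@@]2(C)CC[C@@](O)(C(C)C)[C@@H]2[C@@H](OC(=O)c2ccc(OC(C)=O)cc2)C1 | intermediate
18 | (3R,3aS,4S,8aR)-3-hydroxy-6,8a-dimethyl-3-(propan-2-yl)-1,2,3,3a,4,5,8,8a-octahydroazulen-4-yl 4-hydroxybenzoate (ferutinine) | CC1=CC[C@@]2(C)CC[C@@](O)(C(C)C)[C@@H]2[C@@H](OC(=O)c2ccc(O)cc2)C1 | target

**Totals:** 8 steps; longest linear sequence 8 steps (from 1).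

**Three steps most likely to fail**

Step 1 (the proposed new method). Risks are C- instead of O-allylation, a poor branched-to-linear ratio, re-ionisation of 3 by the catalyst before the rearrangement, and loss of enantiopurity through a boat Claisen pathway. The fallback uses known chemistry, sets out from 1 and comes back at 4. Mitsunobu etherification of 1 with purchased (S)-but-3-en-2-ol (PPh3, DIAD, THF, 0 °C; SN2 inversion at the carbinol carbon) gives 3, this time isolated. Heating in toluene (Claisen rearrangement of a diosphenol allyl ether with chair-wise chirality transfer) gives 4. No compound outside the list arises (F0).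

Step 6. Risks are the facial selectivity at C6 (the ligand must override the substrate), cis protonation at C5, and base-induced migration of the C8=C9 alkene of 11 into conjugation. The fallback sets out from 11 and comes back at 15; it moves the C6 stereocontrol from the C–O addition to a directed ketone reduction. Borylation/oxidation with an achiral ligand (Xantphos) gives whichever alcohol the substrate prefers, taken here as the C6-epimeric hydroxy ketone F1. Addition of 14 with CeCl3 gives 6-epi-jaeschkeanadiol F2, and Dess–Martin oxidation gives the 4-hydroxy-6-ketone F3. Me4NBH(OAc)3 (MeCN–AcOH, −20 °C; Evans–Saksena reduction) then delivers hydride internally from the C4 oxygen to the β face of C6 and gives 15.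

Step 7. Risks are enolisation, β-hydride reduction by the isopropyl reagent, retro-aldol cleavage of the β-alkoxide, and attack from the wrong face. The fallback sets out from 13 and comes back at 15. Prop-1-en-2-ylmagnesium bromide with CeCl3 (no β-hydrogen, smaller and less basic) gives the isopropenyl diol F4. Hydrogenation with RhCl(PPh3)3 (H2, 1 atm, benzene) saturates only the 1,1-disubstituted alkene and gives 15.

**Further compounds**
F0 | step 1 | none | none
F1 | step 6 | (3aR,8R,8aS)-8-hydroxy-3a,6-dimethyl-3,3a,4,7,8,8a-hexahydroazulen-1(2H)-one | CC1=CC[C@@]2(C)CCC(=O)[C@@H]2[C@H](O)C1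
F2 | step 6 | (3R,3aS,4R,8aR)-6,8a-dimethyl-3-(propan-2-yl)-1,2,3,3a,4,5,8,8a-octahydroazulene-3,4-diol | CC1=CC[C@@]2(C)CC[C@@](O)(C(C)C)[C@@H]2[C@H](O)C1
F3 | step 6 | (3R,3aR,8aR)-3-hydroxy-6,8a-dimethyl-3-(propan-2-yl)-2,3,3a,5,8,8a-hexahydroazulen-4(1H)-one | CC1=CC[C@@]2(C)CC[C@@](O)(C(C)C)[C@@H]2C(=O)C1
F4 | step 7 | (3S,3aS,4S,8aR)-6,8a-dimethyl-3-(prop-1-en-2-yl)-1,2,3,3a,4,5,8,8a-octahydroazulene-3,4-diol | CC1=CC[C@@]2(C)CC[C@@](O)(C(C)=C)[C@@H]2[C@@H](O)C1
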